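**Plan**

- Ret­rosynthesis: the hydroquinone is traced back to its 2'-O-methyl ether methyl ester, and the benzene ring is then cut at C1'–C2' and C5'–C6'.
- Enabling feature: the ring is a 2-acyl-1,4-dioxygenated benzene. C1' (acyl-bearing) and the adjacent C6'–H are the two carbons of a terminal ynone, and C2'(O)–C3'–C4'–C5'(O), with its para oxygens, is the diene carbon set of 2-methoxyfuran.
- The ynone is cut back to the CH2CO2H arm of a 2-substituted succinate, the C2–CH2CO bond is cut as an auxiliary-controlled enolate alkylation, and the C13 acyl chain is cut at C3–C4 into geranyl bromide and a three-carbon Grignard reagent.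
- Forward: chain (steps 1–2), imide and alkylation (3–4), carboxyl differentiation and ynone (5–9), benzene ring by cycloaddition–aromatisation (10, the only ring made), ester hydrolysis and O-demethylation through the quinone (11–12).
- Stereochemistry: the single centre (2S) is set in step 4 by (R)-4-benzyl-2-oxazolidinone and is not enolised afterwards; the 5E alkene is carried over unchanged from geranyl bromide.

Key step: step 10

Assumption: the cycloaddition is taken to follow the electronically preferred orientation (methoxy-bearing furan carbon to the acyl-bearing alkyne carbon), giving 23; the opposite orientation would give the isomeric monomethyl ether, which steps 11 and 12 would convert into the same target.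

**Route**

Step 1
Reactants: 1 geranyl bromide [(2E)-1-bromo-3,7-dimethylocta-2,6-diene]; 2 3-chloropropan-1-ol
Product: 4 (5E)-6,10-dimethylundeca-5,9-dien-1-ol, via chloromagnesium 3-(chloromagnesio)propan-1-olate 3 (not isolated)
Conditions: 2, MeMgCl, THF, −20 °C; Mg, reflux; then 1, Li2CuCl4 (3 mol %), THF, −40 → 0 °C; aq NH4Cl
Reagents that add atoms: none
Why: Copper-catalysed (Kochi-type) cross-coupling of a primary alkylmagnesium reagent with a primary allylic bromide in THF should proceed by direct substitution at the CH2Br carbon with retention of the E alkene, the magnesium alkoxide end of 3 being a spectator, so one operation adds C1–C3 of the chain.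

Step 2
Reactants: 4 (5E)-6,10-dimethylundeca-5,9-dien-1-ol
Product: 5 (5E)-6,10-dimethylundeca-5,9-dienoic acid
Conditions: TEMPO (20 mol %), PhI(OAc)2 (2.2 equiv), MeCN/H2O (1:1), rt
Reagents that add atoms: water, O
Why: Oxoammonium-mediated oxidation (TEMPO with PhI(OAc)2 in aqueous acetonitrile) takes a primary alcohol through the aldehyde hydrate to the carboxylic acid under near-neutral conditions that leave trisubstituted alkenes alone.

Step 3
Reactants: 5 (5E)-6,10-dimethylundeca-5,9-dienoic acid; 6 (R)-4-benzyl-2-oxazolidinone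
Product: 8 (4R)-4-benzyl-3-[(5E)-6,10-dimethylundeca-5,9-dienoyl]-1,3-oxazolidin-2-one, via mixed pivalic anhydride 7 (not isolated)
Conditions: PivCl, Et3N, THF, −20 °C; then 6, LiCl, −20 °C → rt
Reagents that add atoms: none
Why: One-pot N-acylation of an oxazolidinone through a mixed pivalic anhydride with LiCl activation is standard, the oxazolidinone attacking the less hindered carbonyl of 7.

Step 4
Reactants: 8 (4R)-4-benzyl-3-[(5E)-6,10-dimethylundeca-5,9-dienoyl]-1,3-oxazolidin-2-one; 9 tert-butyl bromoacetate
Product: 11 tert-butyl (3S,6E)-3-{[(4R)-4-benzyl-2-oxo-1,3-oxazolidin-3-yl]carbonyl}-7,11-dimethyldodeca-6,10-dienoate, via sodium Z-enolate 10 (not isolated)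
Conditions: NaN(SiMe3)2, THF, −78 °C; then 9, −78 → −45 °C; aq NH4Cl
Reagents that add atoms: none
Why: Evans asymmetric alkylation, in which the chelated sodium Z-enolate 10 is alkylated by the activated bromide on the face opposite the benzyl group; with the (R)-auxiliary this sets the new centre as S (C2 of the target).

Step 5
Reactants: 11 tert-butyl (3S,6E)-3-{[(4R)-4-benzyl-2-oxo-1,3-oxazolidin-3-yl]carbonyl}-7,11-dimethyldodeca-6,10-dienoate
Product: 13 (2S,5E)-2-(2-tert-butoxy-2-oxoethyl)-6,10-dimethylundeca-5,9-dienoic acid, via peroxy acid 12 (not isolated)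
Conditions: LiOH, H2O2, THF/H2O (3:1), 0 °C; aq Na2SO3; then 1 M HCl to pH 3
Reagents that add atoms: hydrogen peroxide, OO
Why: Hydroperoxide cleavage of an N-acyloxazolidinone attacks the exocyclic carbonyl selectively and without epimerisation, the tert-butyl ester resists it, and reduction of the percarboxylate 12 with sulfite before acidification keeps the alkenes from being epoxidised.

Step 6
Reactants: 13 (2S,5E)-2-(2-tert-butoxy-2-oxoethyl)-6,10-dimethylundeca-5,9-dienoic acid
Product: 14 4-tert-butyl 1-methyl (2S)-2-[(3E)-4,8-dimethylnona-3,7-dien-1-yl]butanedioate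
Conditions: MeI, K2CO3, DMF, rt
Reagents that add atoms: iodomethane, CI
Why: SN2 O-alkylation of the potassium carboxylate with iodomethane gives the methyl ester under conditions too weakly basic to enolise the stereocentre or touch the tert-butyl ester.

Step 7
Reactants: 14 4-tert-butyl 1-methyl (2S)-2-[(3E)-4,8-dimethylnona-3,7-dien-1-yl]butanedioate
Product: 16 (3S,6E)-3-(methoxycarbonyl)-7,11-dimethyldodeca-6,10-dienoic acid, via trimethylsilyl ester 15 (not isolated)
Conditions: TMSOTf, 2,6-lutidine, CH2Cl2, 0 °C → rt; then pH 4 phosphate buffer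
Reagents that add atoms: none
Why: Silyl-triflate-mediated tert-butyl ester cleavage, in which silylation of the ester carbonyl is followed by loss of the tert-butyl cation as isobutene; 2,6-lutidine keeps the medium free of protic acid so the trisubstituted alkenes are not protonated, and the methyl ester, which cannot ionise, stays.

Step 8
Reactants: 16 (3S,6E)-3-(methoxycarbonyl)-7,11-dimethyldodeca-6,10-dienoic acid; 17 ethynyltrimethylsilane
Product: 19 methyl (2S,5E)-6,10-dimethyl-2-[2-oxo-4-(trimethylsilyl)but-3-yn-1-yl]undeca-5,9-dienoate, via acid chloride 18 (not isolated)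
Conditions: 1-chloro-N,N,2-trimethylprop-1-en-1-amine, CH2Cl2, 0 °C → rt; then 17, PdCl2(PPh3)2 (2 mol %), CuI (4 mol %), Et3N (1.2 equiv), THF, rt
Reagents that add atoms: none
Why: The α-chloroenamine converts the acid into chloride 18 without releasing HCl, and the acyl Sonogashira coupling of an acid chloride with a terminal alkyne at room temperature gives the silyl ynone while leaving the ester and the isolated alkenes untouched.

Step 9
Reactants: 19 methyl (2S,5E)-6,10-dimethyl-2-[2-oxo-4-(trimethylsilyl)but-3-yn-1-yl]undeca-5,9-dienoate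
Product: 20 methyl (2S,5E)-6,10-dimethyl-2-(2-oxobut-3-yn-1-yl)undeca-5,9-dienoate
Conditions: Na2B4O7·10H2O (0.1 equiv), MeOH/H2O (10:1), rt, short contact time
Reagents that add atoms: none
Why: Base-catalysed protodesilylation of an alkynylsilane activated by the conjugated carbonyl proceeds with catalytic borax at near-neutral pH, mild enough to avoid methanol addition to the ynone and enolisation at C2.

Step 10
Reactants: 20 methyl (2S,5E)-6,10-dimethyl-2-(2-oxobut-3-yn-1-yl)undeca-5,9-dienoate; 21 2-methoxyfuran
Product: 23 methyl (2S,5E)-2-[2-(5-hydroxy-2-methoxyphenyl)-2-oxoethyl]-6,10-dimethylundeca-5,9-dienoate, via 1-methoxy-7-oxanorbornadiene cycloadduct 22 (not isolated)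
Conditions: 21 (3 equiv), CH2Cl2, 0 °C → rt, dark, acid-free glassware; then ZnI2 (5 mol %), rt
Reagents that add atoms: none
Why: The electron-rich furan (largest HOMO coefficient at C5) and the electron-poor terminal ynone (largest LUMO coefficient at the CH terminus) should combine in an asynchronous normal-demand Diels–Alder reaction that joins furan C5 to the alkyne CH carbon and the methoxy-bearing C2 to the acyl-bearing carbon, giving the oxabicycle 22. The bridging C–O bond at the ketal carbon then ionises with help from the methoxy oxygen and the proton at the other bridgehead is lost, so 22 aromatises to the 4-methoxyphenol 23; the closest known reaction type is the cycloaddition of 2-alkoxyfurans with acetylenic esters and ketones followed by ring opening to hydroquinone monoethers. The six-membered carbocycle is closed by intermolecular [4+2] cycloaddition, both ring bonds (C1'–C2' and C5'–C6') being made to the two alkyne carbons in one operation, and no tether is involved. No stereocentre is created in the product, since the two bridgehead centres of 22 are erased on aromatisation, and the C2 centre is untouched because nothing in the medium enolises the ester. The step needs chemoselectivity for the ynone over the two trisubstituted alkenes, secured because the ynone is the only electron-poor π bond offered to an electron-rich diene, and ring closure in preference to simple conjugate addition of the furan, favoured by aprotic neutral conditions in which the zwitterion from attack at C5 can only collapse onto the oxocarbenium carbon. Regiochemistry is not critical, because the other orientation would give the isomeric monomethyl ether of the same hydroquinone.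

Step 11
Reactants: 23 methyl (2S,5E)-2-[2-(5-hydroxy-2-methoxyphenyl)-2-oxoethyl]-6,10-dimethylundeca-5,9-dienoate
Product: 24 (2S,5E)-2-[2-(5-hydroxy-2-methoxyphenyl)-2-oxoethyl]-6,10-dimethylundeca-5,9-dienoic acid
Conditions: LiOH·H2O, THF/MeOH/H2O (3:1:1), 0 °C → rt, argon; then 1 M HCl
Reagents that add atoms: lithium hydroxide, [Li+].[OH-]
Why: Saponification of the methyl ester with LiOH, in which the phenol is merely deprotonated, the aryl methyl ether is inert, and C2 becomes a carboxylate α-carbon that resists enolisation.

Step 12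
Reactants: 24 (2S,5E)-2-[2-(5-hydroxy-2-methoxyphenyl)-2-oxoethyl]-6,10-dimethylundeca-5,9-dienoic acid
Product: 26 (2S,5E)-2-[2-(2,5-dihydroxyphenyl)-2-oxoethyl]-6,10-dimethylundeca-5,9-dienoic acid, via acylbenzoquinone 25 (not isolated)
Conditions: (NH4)2Ce(NO3)6 (2.2 equiv), MeCN/H2O (2:1), 0 °C, 10 min; then aq Na2S2O4, EtOAc, rt
Reagents that add atoms: water, O
Why: Oxidative demethylation of a 4-methoxyphenol by (NH4)2Ce(NO3)6 (two one-electron oxidations, water adding at the methoxy-bearing carbon and methanol leaving) should give the acylquinone far faster than the isolated alkenes are oxidised, and dithionite reduction of the quinone in the same work-up gives the hydroquinone.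

**Compound list**

1 | geranyl bromide, (2E)-1-bromo-3,7-dimethylocta-2,6-diene | CC(C)=CCC/C(C)=C/CBr | starting material
2 | 3-chloropropan-1-ol | OCCCCl | starting material
3 | chloromagnesium 3-(chloromagnesio)propan-1-olate (formed in the flask) | Cl[Mg]CCCO[Mg]Cl | intermediate
4 | (5E)-6,10-dimethylundeca-5,9-dien-1-ol | CC(C)=CCC/C(C)=C/CCCCO | intermediate
5 | (5E)-6,10-dimethylundeca-5,9-dienoic acid | CC(C)=CCC/C(C)=C/CCCC(=O)O | intermediate
6 | (R)-4-benzyl-2-oxazolidinone | O=C1N[C@H](Cc2ccccc2)CO1 | starting material
7 | (5E)-6,10-dimethylundeca-5,9-dienoic pivalic anhydride (formed in the flask) | CC(C)=CCC/C(C)=C/CCCC(=O)OC(=O)C(C)(C)C | intermediate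
8 | (4R)-4-benzyl-3-[(5E)-6,10-dimethylundeca-5,9-dienoyl]-1,3-oxazolidin-2-one | CC(C)=CCC/C(C)=C/CCCC(=O)N1[C@H](Cc2ccccc2)COC1=O | intermediate
9 | tert-butyl bromoacetate | CC(C)(C)OC(=O)CBr | starting material
10 | sodium Z-enolate of imide 8 (formed in the flask) | CC(C)=CCC/C(C)=C/CC/C=C(\O[Na])N1[C@H](Cc2ccccc2)COC1=O | intermediate
11 | tert-butyl (3S,6E)-3-{[(4R)-4-benzyl-2-oxo-1,3-oxazolidin-3-yl]carbonyl}-7,11-dimethyldodeca-6,10-dienoate | CC(C)=CCC/C(C)=C/CC[C@@H](CC(=O)OC(C)(C)C)C(=O)N1[C@H](Cc2ccccc2)COC1=O | intermediate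
12 | (2S,5E)-2-(2-tert-butoxy-2-oxoethyl)-6,10-dimethylundeca-5,9-dieneperoxoic acid (formed in the flask) | CC(C)=CCC/C(C)=C/CC[C@@H](CC(=O)OC(C)(C)C)C(=O)OO | intermediate
13 | (2S,5E)-2-(2-tert-butoxy-2-oxoethyl)-6,10-dimethylundeca-5,9-dienoic acid | CC(C)=CCC/C(C)=C/CC[C@@H](CC(=O)OC(C)(C)C)C(=O)O | intermediate
14 | 4-tert-butyl 1-methyl (2S)-2-[(3E)-4,8-dimethylnona-3,7-dien-1-yl]butanedioate | CC(C)=CCC/C(C)=C/CC[C@@H](CC(=O)OC(C)(C)C)C(=O)OC | intermediate
15 | 1-methyl 4-trimethylsilyl (2S)-2-[(3E)-4,8-dimethylnona-3,7-dien-1-yl]butanedioate (formed in the flask) | CC(C)=CCC/C(C)=C/CC[C@@H](CC(=O)O[Si](C)(C)C)C(=O)OC | intermediate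
16 | (3S,6E)-3-(methoxycarbonyl)-7,11-dimethyldodeca-6,10-dienoic acid | CC(C)=CCC/C(C)=C/CC[C@@H](CC(=O)O)C(=O)OC | intermediate
17 | ethynyltrimethylsilane | C#C[Si](C)(C)C | starting material
18 | methyl (2S,5E)-2-(2-chloro-2-oxoethyl)-6,10-dimethylundeca-5,9-dienoate (formed in the flask) | CC(C)=CCC/C(C)=C/CC[C@@H](CC(=O)Cl)C(=O)OC | intermediate
19 | methyl (2S,5E)-6,10-dimethyl-2-[2-oxo-4-(trimethylsilyl)but-3-yn-1-yl]undeca-5,9-dienoate | CC(C)=CCC/C(C)=C/CC[C@@H](CC(=O)C#C[Si](C)(C)C)C(=O)OC | intermediate
20 | methyl (2S,5E)-6,10-dimethyl-2-(2-oxobut-3-yn-1-yl)undeca-5,9-dienoate | CC(C)=CCC/C(C)=C/CC[C@@H](CC(=O)C#C)C(=O)OC | intermediate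
21 | 2-methoxyfuran | COc1ccco1 | starting material
22 | methyl (2S,5E)-2-[2-(1-methoxy-7-oxabicyclo[2.2.1]hepta-2,5-dien-2-yl)-2-oxoethyl]-6,10-dimethylundeca-5,9-dienoate (both bridgehead diastereomers; formed in the flask) | CC(C)=CCC/C(C)=C/CC[C@@H](CC(=O)C1=CC2C=CC1(OC)O2)C(=O)OC | intermediate
23 | methyl (2S,5E)-2-[2-(5-hydroxy-2-methoxyphenyl)-2-oxoethyl]-6,10-dimethylundeca-5,9-dienoate | CC(C)=CCC/C(C)=C/CC[C@@H](CC(=O)c1cc(O)ccc1OC)C(=O)OC | intermediate
24 | (2S,5E)-2-[2-(5-hydroxy-2-methoxyphenyl)-2-oxoethyl]-6,10-dimethylundeca-5,9-dienoic acid | CC(C)=CCC/C(C)=C/CC[C@@H](CC(=O)c1cc(O)ccc1OC)C(=O)O | intermediate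
25 | (2S,5E)-2-[2-(3,6-dioxocyclohexa-1,4-dien-1-yl)-2-oxoethyl]-6,10-dimethylundeca-5,9-dienoic acid (formed in the flask) | CC(C)=CCC/C(C)=C/CC[C@@H](CC(=O)C1=CC(=O)C=CC1=O)C(=O)O | intermediate
26 | (2S,5E)-2-[2-(2,5-dihydroxyphenyl)-2-oxoethyl]-6,10-dimethylundeca-5,9-dienoic acid (CNP0303798.1) | CC(C)=CCC/C(C)=C/CC[C@@H](CC(=O)c1cc(O)ccc1O)C(=O)O | target

**Step count and risks**

Total step count: 12. Longest linear sequence: 12 steps (1 → 26); compounds 2, 6, 9, 17 and 21 are commercial and enter without steps of their own.

Steps most likely to fail, riskiest first: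

1. Step 10. The furan may add through C5 to the ynone terminus and be protonated before the second bond forms, traces of acid may hydrolyse 2-methoxyfuran, and the terminal ynone may oligomerise. The fallback brings in the aryl ring preformed; it sets out from acid 16 (through its chloride 18, made as in step 8) and comes back at 23. Commercial 3-bromo-4-methoxyphenol would be silylated (TBSCl, imidazole, DMF) to tert-butyl(3-bromo-4-methoxyphenoxy)dimethylsilane F1. Magnesium insertion (Mg, THF) would give [5-(tert-butyldimethylsilyloxy)-2-methoxyphenyl]magnesium bromide F2. Fe(acac)3-catalysed acylation of F2 with 18 at −78 °C, where the acid chloride reacts far faster than the methyl ester, would give methyl (2S,5E)-2-{2-[5-(tert-butyldimethylsilyloxy)-2-methoxyphenyl]-2-oxoethyl}-6,10-dimethylundeca-5,9-dienoate F3. Bu4NF buffered with AcOH in THF would then release 23, and steps 11 and 12 follow unchanged.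

2. Step 12. The oxidant may attack the trisubstituted alkenes (nitrate addition or over-oxidation), or the transient acylquinone may be captured by a chain alkene or the carboxyl group before it is reduced. The fallback replaces oxidation–reduction by chelation-assisted nucleophilic demethylation; it sets out from 23 and comes back at 26. MgI2·OEt2 in toluene/THF at 60 °C should cleave only the methyl ether ortho to the ketone, giving methyl (2S,5E)-2-[2-(2,5-dihydroxyphenyl)-2-oxoethyl]-6,10-dimethylundeca-5,9-dienoate F4. Hydrolysis with LiOH in degassed THF/H2O under argon, with acidification in the presence of Na2S2O4, would give 26.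

3. Step 8. The acid chloride may form a ketene with the amine base, the methoxy group may migrate between the two carboxyl carbons through a cyclic acyloxonium ion so that the wrong carboxyl is converted, and the alkyne may homocouple. The fallback replaces the palladium-catalysed coupling by acetylide addition to an N-methoxy-N-methylamide; it sets out from 16 and comes back at 20, so it also bypasses step 9. Coupling of 16 with MeNHOMe·HCl (EDC·HCl, N-methylmorpholine, CH2Cl2) would give methyl (2S,5E)-2-{2-[methoxy(methyl)amino]-2-oxoethyl}-6,10-dimethylundeca-5,9-dienoate F5. Ethynylmagnesium bromide (THF, −20 → 0 °C, cold dilute HCl quench) should add to the chelating amide in preference to the α-branched methyl ester and give 20 directly.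

**Further compounds**

F1 | step 10 | tert-butyl(3-bromo-4-methoxyphenoxy)dimethylsilane | COc1ccc(O[Si](C)(C)C(C)(C)C)cc1Br
F2 | step 10 | [5-(tert-butyldimethylsilyloxy)-2-methoxyphenyl]magnesium bromide | COc1ccc(O[Si](C)(C)C(C)(C)C)cc1[Mg]Br
F3 | step 10 | methyl (2S,5E)-2-{2-[5-(tert-butyldimethylsilyloxy)-2-methoxyphenyl]-2-oxoethyl}-6,10-dimethylundeca-5,9-dienoate | CC(C)=CCC/C(C)=C/CC[C@@H](CC(=O)c1cc(O[Si](C)(C)C(C)(C)C)ccc1OC)C(=O)OC
F4 | step 12 | methyl (2S,5E)-2-[2-(2,5-dihydroxyphenyl)-2-oxoethyl]-6,10-dimethylundeca-5,9-dienoate | CC(C)=CCC/C(C)=C/CC[C@@H](CC(=O)c1cc(O)ccc1O)C(=O)OC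
F5 | step 8 | methyl (2S,5E)-2-{2-[methoxy(methyl)amino]-2-oxoethyl}-6,10-dimethylundeca-5,9-dienoate | CC(C)=CCC/C(C)=C/CC[C@@H](CC(=O)N(C)OC)C(=O)OC
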